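**Plan**

1. Retrosynthesis: free the C8–OH from a MOM ether and take C9=O back to a carbinol whose oxygen carries the C12 acyl group (six-membered lactone in place of the γ-lactone on O6). Then cut C6–C7 to a C6 aldehyde and a 3-(bromomethyl)pentenolide, cut the pentenolide at C7=C11 (metathesis) and O9–C12 (ester), then cut C8–C9 (alkoxyallylboration), which leaves a geraniol-derived C1–C6/C9/C10 chain.
2. Enabling feature: C7 is the γ-carbon of the 2-methylene-acyl unit C13=C11–C12(=O) and C6 bears oxygen, so C6–C7 is the bond an allyl metal makes with an aldehyde; both carbons are electrophilic in the precursor and are joined after reductive polarity reversal. The C8/C9 glycol beside it allows a temporary six-membered lactone (O9–C12–C11=C7–C8–C9) that locks the allyl geometry and tethers it at C9.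
3. Forward order: geraniol → epoxide → anti-diol with the isobutyrate on O5 → C9 oxidation, hydrogenation, aldehyde → alkoxyallylboration (C7, C8) → pentenolide by acylation and ring-closing metathesis → C6 aldehyde → ten-membered ring by C6–C7 closure → lactone shift O9→O6 (γ-lactone) → C9 ketone → free C8–OH.
4. Stereochemistry: C4/C5 from Sharpless epoxidation and inverting hydrolysis; C10 from catalytic hydrogenation; C8 and a temporary C9 centre from the Brown reagent; C7 and C6 relayed from C8/C9 in the key step by the lactone ring, the tether and a chair transition state; the C9 centre is then erased by oxidation.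

Key step: step 14

Remark on numbering: C1–C15 are the germacrane locants of the target (ring C1–C10, methyl C14 on C10, methyl C15 on C4, C11 bearing exocyclic C13, carbonyl C12). Compounds 2–8 are named as octane derivatives. CIP letters change where priorities change (C5 in 19, C7 in 22) without any change in space.

Assumption: in step 6 the ligand hand is the one that delivers hydrogen to the face giving the (S)-methyl centre; the sense is checked on a model substrate.

**Step 1**
Reactants: 1 geraniol
Product: 2 (2S,3S)-2,3-epoxygeraniol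
Conditions: Ti(OiPr)4 (5 mol%), L-(+)-diethyl tartrate (7 mol%), t-BuOOH, 4 Å MS, CH2Cl2, −20 °C
Reagents that add atoms: tert-butyl hydroperoxide, CC(C)(C)OO
Why: Sharpless asymmetric epoxidation, in which titanium binds the allylic alcohol so that only the C2=C3 alkene reacts and the L-tartrate ligand delivers oxygen to the face that gives the (2S,3S)-epoxide.

**Step 2**
Reactants: 2 (2S,3S)-2,3-epoxygeraniol
Product: 3 (2S,3R)-3,7-dimethyloct-6-ene-1,2,3-triol
Conditions: HClO4 (cat.), THF/H2O, 0 °C to rt
Reagents that add atoms: water, O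
Why: Acid-catalysed epoxide hydrolysis, in which water should open the protonated epoxide at the tertiary carbon (better cation-stabilised and remote from the CH2OH group) with inversion, turning the (E)-derived epoxide into the anti tertiary/secondary diol (future C4 R and C5 S).

**Step 3**
Reactants: 3 (2S,3R)-3,7-dimethyloct-6-ene-1,2,3-triol
Product: 4 (2S,3R)-1-(tert-butyldimethylsilyloxy)-3,7-dimethyloct-6-ene-2,3-diol
Conditions: TBSCl, imidazole, CH2Cl2, 0 °C
Reagents that add atoms: tert-butyldimethylsilyl chloride, CC(C)(C)[Si](C)(C)Cl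
Why: Silyl ether formation, selective for the primary hydroxyl over the secondary and tertiary ones on steric grounds.

**Step 4**
Reactants: 4 (2S,3R)-1-(tert-butyldimethylsilyloxy)-3,7-dimethyloct-6-ene-2,3-diol
Product: 5 (2S,3R)-1-(tert-butyldimethylsilyloxy)-3-hydroxy-3,7-dimethyloct-6-en-2-yl 2-methylpropanoate
Conditions: i-PrCOCl, pyridine, DMAP (cat.), CH2Cl2, 0 °C to rt
Reagents that add atoms: isobutyryl chloride, CC(C)C(=O)Cl
Why: Acylation of the only secondary hydroxyl (the tertiary one is inert under these conditions), which places the natural ester on O5 at the one point where no other secondary alcohol competes.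

**Step 5**
Reactants: 5 (2S,3R)-1-(tert-butyldimethylsilyloxy)-3-hydroxy-3,7-dimethyloct-6-en-2-yl 2-methylpropanoate
Product: 6 (2S,3R,6E)-1-(tert-butyldimethylsilyloxy)-3,8-dihydroxy-3,7-dimethyloct-6-en-2-yl 2-methylpropanoate
Conditions: SeO2 (cat.), t-BuOOH, salicylic acid (cat.), CH2Cl2, rt
Reagents that add atoms: selenium dioxide, O=[Se]=O (oxygen carrier); tert-butyl hydroperoxide, CC(C)(C)OO (terminal oxidant)
Why: Selenium dioxide allylic oxidation (ene reaction, then 2,3-sigmatropic shift), which on a trisubstituted isopropylidene group selects the (E)-methyl and gives the (E)-allylic alcohol at the future C9.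

**Step 6**
Reactants: 6 (2S,3R,6E)-1-(tert-butyldimethylsilyloxy)-3,8-dihydroxy-3,7-dimethyloct-6-en-2-yl 2-methylpropanoate
Product: 7 (2S,3R,7S)-1-(tert-butyldimethylsilyloxy)-3,8-dihydroxy-3,7-dimethyloctan-2-yl 2-methylpropanoate
Conditions: H2 (50 bar), [Ir(cod)(tBu-PHOX)]BArF (1 mol%, the enantiomer that gives the (S)-methyl centre), CH2Cl2, rt
Reagents that add atoms: none
Why: Iridium-catalysed asymmetric hydrogenation of a trisubstituted (E)-2-methyl allylic alcohol, the only C=C bond in the molecule, in which the chiral P,N ligand selects the alkene face and so sets the C10 methyl centre (S) by catalyst control.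

**Step 7**
Reactants: 7 (2S,3R,7S)-1-(tert-butyldimethylsilyloxy)-3,8-dihydroxy-3,7-dimethyloctan-2-yl 2-methylpropanoate
Product: 8 (2S,3R,7S)-1-(tert-butyldimethylsilyloxy)-3-hydroxy-3,7-dimethyl-8-oxooctan-2-yl 2-methylpropanoate
Conditions: Dess–Martin periodinane, CH2Cl2, 0 °C to rt; used crude
Reagents that add atoms: none
Why: Dess–Martin oxidation of the primary alcohol (the tertiary alcohol cannot react) under non-basic conditions that should not epimerise the α-methyl aldehyde.

**Step 8**
Reactants: 9 allyl alcohol
Product: 10 allyl methoxymethyl ether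
Conditions: MOMCl, i-Pr2NEt, CH2Cl2, 0 °C to rt
Reagents that add atoms: chloromethyl methyl ether, COCCl
Why: O-alkylation of the alcohol by the reactive α-chloro ether (acetal formation), a standard preparation of this allyl ether.

**Step 9**
Reactants: 8 (2S,3R,7S)-1-(tert-butyldimethylsilyloxy)-3-hydroxy-3,7-dimethyl-8-oxooctan-2-yl 2-methylpropanoate; 10 allyl methoxymethyl ether
Product: 13 (2S,3R,7S,8S,9S)-1-(tert-butyldimethylsilyloxy)-3,8-dihydroxy-9-(methoxymethoxy)-3,7-dimethylundec-10-en-2-yl 2-methylpropanoate, via allylborane 11 (not isolated), via borinate ester 12 (not isolated)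
Conditions: 10, s-BuLi, THF, −78 °C; (+)-Ipc2BOMe, then BF3·OEt2; then 8, −78 °C; then H2O2, pH 7 buffer, 0 °C to rt
Reagents that add atoms: none
Why: Brown (Z)-γ-alkoxyallylboration through a closed chair transition state, in which the Z geometry of the boron reagent gives the syn C8/C9 relationship and the isopinocampheyl groups from (−)-α-pinene direct attack to the Re face of the aldehyde (C9 S, hence C8 S), which is also the anti-Felkin sense that Z-configured allylboron reagents prefer with α-methyl aldehydes, so reagent and substrate are matched.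

**Step 10**
Reactants: 13 (2S,3R,7S,8S,9S)-1-(tert-butyldimethylsilyloxy)-3,8-dihydroxy-9-(methoxymethoxy)-3,7-dimethylundec-10-en-2-yl 2-methylpropanoate; 14 2-(bromomethyl)acrylic acid
Product: 16 C9 2-(bromomethyl)acrylate of 13, via acid chloride 15 (not isolated)
Conditions: 14, (COCl)2, DMF (cat.), CH2Cl2, 0 °C to rt; then 13, 2,6-lutidine, CH2Cl2, 0 °C to rt
Reagents that add atoms: none
Why: Esterification of the only secondary alcohol through the acid chloride with a hindered, non-nucleophilic base, which avoids SN2′ attack of an amine on the allylic bromide and leaves the tertiary C4–OH untouched.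

**Step 11**
Reactants: 16 C9 2-(bromomethyl)acrylate of 13
Product: 17 (5S,6S)-3-(bromomethyl)-5-(methoxymethoxy)-5,6-dihydro-2H-pyran-2-one whose C6 (= C9) carries the (10S)-C10–C1–C2–C3–(4R)-C4(OH)(CH3)–(5S)-C5(O-isobutyryl)–C6H2OTBS chain
Conditions: second-generation Grubbs catalyst RuCl2(=CHPh)(PCy3)(H2IMes) (10 mol%), toluene (2 mM), 80 °C
Reagents that add atoms: none
Why: Ring-closing metathesis between the vinyl group and the 2-substituted acrylate (six-membered unsaturated lactone with loss of ethylene), which creates the C7=C11 bond and, by the ring, holds C8 cis to the carbonyl; no stereocentre is touched.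

**Step 12**
Reactants: 17 pentenolide bromide silyl ether
Product: 18 the C6 primary alcohol corresponding to 17 (4R,5S,8S,9S,10S)
Conditions: aq. HF (48%), MeCN, 0 °C
Reagents that add atoms: none
Why: Acidic fluoride cleavage of the primary silyl ether; the amine-free acidic medium spares the allylic bromide and the MOM acetal and should suppress the base-promoted 1,2-shift of the isobutyrate to the new primary hydroxyl.

**Step 13**
Reactants: 18 pentenolide bromide alcohol
Product: 19 pentenolide bromide aldehyde (C6 = CHO; 4R,5R,8S,9S,10S)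
Conditions: Dess–Martin periodinane, CH2Cl2, 0 °C to rt; used at once
Reagents that add atoms: none
Why: Dess–Martin oxidation of the primary alcohol to the α-acyloxy aldehyde under neutral conditions that leave the allylic bromide, the lactone and the tertiary alcohol intact.

**Step 14**
Reactants: 19 pentenolide bromide aldehyde
Product: 22 (4R,5S,6R,7R,8S,9S,10S)-4,6-dihydroxy-5-(isobutyryloxy)-8-(methoxymethoxy)germacr-11(13)-en-12,9-olide (ten-membered ring bridged by the six-membered lactone), via allylchromium dichloride 20 (not isolated), via chromium alkoxide 21 (not isolated)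
Conditions: CrCl2 (6 equiv), THF/DMF (10:1), rt, 19 added by syringe pump over 12 h (final 2 mM); then H2O
Reagents that add atoms: none
Why: Chromium dichloride reduces the allylic C13–Br bond by two one-electron transfers to the allylchromium 20, which adds through its γ-carbon C7 to the C6 aldehyde in a closed six-membered chair transition state with allylic transposition, leaving C13 as the exocyclic methylene; the closest known reaction type is the intramolecular Nozaki–Hiyama (Barbier-type) allylation of aldehydes by 2-(bromomethyl)-2-enoates, known for medium-ring closure. The ten-membered carbocycle closes by exo attack on the aldehyde carbon (10-exo-trig at C6, SE2′ at the allyl unit) and is bridged across C7–C9 by the pentenolide. C7 is controlled by the tether: the chain starts at C9 and can reach only the pentenolide face on which C10 stands, cis to the C8 ether (cis-1,3 bridging), and because C8/C9 were set syn this is the target configuration. C6 is controlled by the chair: the lactone ring holds C8 trans to the CH2Cr carbon (an E-type allyl metal that cannot isomerise) and C5 takes the equatorial place gauche to C8, which the short tether also demands, so the anti C6–O/C7–C8 adduct (the later trans-fused γ-lactone) should form. The step needs aldehyde-over-ester chemoselectivity (inherent to allylchromium reagents), γ- over α-attack (closed transition state) and ring closure over oligomerisation (slow addition at high dilution).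

**Step 15**
Reactants: 22 bridged hydroxy lactone
Product: 23 (4R,5S,6R,7S,8S,9S,10S)-4,9-dihydroxy-5-(isobutyryloxy)-8-(methoxymethoxy)germacr-11(13)-en-12,6-olide
Conditions: PPTS (0.2 equiv), toluene, 40 °C
Reagents that add atoms: none
Why: Acid-catalysed intramolecular transesterification (translactonisation), in which the C6 hydroxyl, held gauche to C11–C12 by the preceding chair, attacks the carbonyl of the strained bridged six-membered lactone and releases O9; the fused five-membered lactone is the thermodynamic sink because any isobutyryl shift between O5 and O6 is reversible while only the O6-free isomer can lactonise, and no stereocentre is touched.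

**Step 16**
Reactants: 23 γ-lactone with free C9 hydroxyl
Product: 24 (4R,5S,6R,7R,8S,10S)-4-hydroxy-5-(isobutyryloxy)-8-(methoxymethoxy)-9-oxogermacr-11(13)-en-12,6-olide
Conditions: Dess–Martin periodinane, CH2Cl2, rt
Reagents that add atoms: none
Why: Dess–Martin oxidation of the only secondary alcohol (the tertiary C4–OH cannot be oxidised), which erases the temporary C9 stereocentre in a non-basic medium that leaves the now enolisable C10 centre alone.

**Step 17**
Reactants: 24 C8 MOM ether of the target
Product: 26 (4R,5S,6R,7S,8S,10S)-4,8-dihydroxy-5-(isobutyryloxy)-9-oxogermacr-11(13)-en-12,6-olide (CNP0270933.1), via bromomethyl ether 25 (not isolated)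
Conditions: Me2BBr, CH2Cl2, −78 °C; then THF/sat. aq. NaHCO3
Reagents that add atoms: none
Why: Lewis-acid cleavage of the methoxymethyl acetal by bromodimethylborane (acetal exchange to a bromomethyl ether that hydrolyses on work-up) at −78 °C, conditions under which the esters, the α-methylene lactone and the ketone are inert and no base is present that could epimerise C8 or C10; the tertiary alcohol is at most borylated transiently and returns on work-up.

**Compound list**

1 | geraniol | CC(C)=CCC/C(C)=C/CO | starting material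
2 | (2S,3S)-2,3-epoxygeraniol | CC(C)=CCC[C@]1(C)O[C@H]1CO | intermediate
3 | (2S,3R)-3,7-dimethyloct-6-ene-1,2,3-triol | CC(C)=CCC[C@@](C)(O)[C@@H](O)CO | intermediate
4 | (2S,3R)-1-(tert-butyldimethylsilyloxy)-3,7-dimethyloct-6-ene-2,3-diol | CC(C)=CCC[C@@](C)(O)[C@@H](O)CO[Si](C)(C)C(C)(C)C | intermediate
5 | (2S,3R)-1-(tert-butyldimethylsilyloxy)-3-hydroxy-3,7-dimethyloct-6-en-2-yl 2-methylpropanoate | CC(C)=CCC[C@@](C)(O)[C@@H](OC(=O)C(C)C)CO[Si](C)(C)C(C)(C)C | intermediate
6 | (2S,3R,6E)-1-(tert-butyldimethylsilyloxy)-3,8-dihydroxy-3,7-dimethyloct-6-en-2-yl 2-methylpropanoate | OC/C(C)=C/CC[C@@](C)(O)[C@@H](OC(=O)C(C)C)CO[Si](C)(C)C(C)(C)C | intermediate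
7 | (2S,3R,7S)-1-(tert-butyldimethylsilyloxy)-3,8-dihydroxy-3,7-dimethyloctan-2-yl 2-methylpropanoate | OC[C@@H](C)CCC[C@@](C)(O)[C@@H](OC(=O)C(C)C)CO[Si](C)(C)C(C)(C)C | intermediate
8 | (2S,3R,7S)-1-(tert-butyldimethylsilyloxy)-3-hydroxy-3,7-dimethyl-8-oxooctan-2-yl 2-methylpropanoate | O=C[C@@H](C)CCC[C@@](C)(O)[C@@H](OC(=O)C(C)C)CO[Si](C)(C)C(C)(C)C | intermediate
9 | allyl alcohol | C=CCO | starting material
10 | allyl methoxymethyl ether | C=CCOCOC | intermediate
11 | [(Z)-3-(methoxymethoxy)allyl]diisopinocampheylborane, isopinocampheyl groups from (−)-α-pinene, formed in the flask | COCO/C=C\CB([C@H]1C[C@H]2C[C@H](C2(C)C)[C@@H]1C)[C@H]1C[C@H]2C[C@H](C2(C)C)[C@@H]1C | intermediate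
12 | O9-diisopinocampheylborinate of 13, formed in the flask | C=C[C@H](OCOC)[C@@H](OB([C@H]1C[C@H]2C[C@H](C2(C)C)[C@@H]1C)[C@H]1C[C@H]2C[C@H](C2(C)C)[C@@H]1C)[C@@H](C)CCC[C@@](C)(O)[C@@H](OC(=O)C(C)C)CO[Si](C)(C)C(C)(C)C | intermediate
13 | (2S,3R,7S,8S,9S)-1-(tert-butyldimethylsilyloxy)-3,8-dihydroxy-9-(methoxymethoxy)-3,7-dimethylundec-10-en-2-yl 2-methylpropanoate (germacrane locants 4R,5S,8S,9S,10S) | C=C[C@H](OCOC)[C@@H](O)[C@@H](C)CCC[C@@](C)(O)[C@@H](OC(=O)C(C)C)CO[Si](C)(C)C(C)(C)C | intermediate
14 | 2-(bromomethyl)acrylic acid | C=C(CBr)C(=O)O | starting material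
15 | 2-(bromomethyl)acryloyl chloride, formed in the flask | C=C(CBr)C(=O)Cl | intermediate
16 | C9 2-(bromomethyl)acrylate of 13 (4R,5S,8S,9S,10S) | C=C[C@H](OCOC)[C@@H](OC(=O)C(=C)CBr)[C@@H](C)CCC[C@@](C)(O)[C@@H](OC(=O)C(C)C)CO[Si](C)(C)C(C)(C)C | intermediate
17 | (5S,6S)-3-(bromomethyl)-5-(methoxymethoxy)-5,6-dihydro-2H-pyran-2-one with the C10–C6 chain on C6, C6–OTBS (4R,5S,8S,9S,10S) | BrCC1=C[C@H](OCOC)[C@H]([C@@H](C)CCC[C@@](C)(O)[C@@H](OC(=O)C(C)C)CO[Si](C)(C)C(C)(C)C)OC1=O | intermediate
18 | pentenolide bromide with free C6 primary alcohol (4R,5S,8S,9S,10S) | BrCC1=C[C@H](OCOC)[C@H]([C@@H](C)CCC[C@@](C)(O)[C@@H](OC(=O)C(C)C)CO)OC1=O | intermediate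
19 | pentenolide bromide C6 aldehyde (4R,5R,8S,9S,10S) | BrCC1=C[C@H](OCOC)[C@H]([C@@H](C)CCC[C@@](C)(O)[C@@H](OC(=O)C(C)C)C=O)OC1=O | intermediate
20 | allylchromium dichloride from 19, formed in the flask | Cl[Cr](Cl)CC1=C[C@H](OCOC)[C@H]([C@@H](C)CCC[C@@](C)(O)[C@@H](OC(=O)C(C)C)C=O)OC1=O | intermediate
21 | O6-chromium dichloride alkoxide of 22, formed in the flask | C=C1C(=O)O[C@@H]2[C@@H](OCOC)[C@H]1[C@@H](O[Cr](Cl)Cl)[C@H](OC(=O)C(C)C)[C@](C)(O)CCC[C@@H]2C | intermediate
22 | (4R,5S,6R,7R,8S,9S,10S)-4,6-dihydroxy-5-(isobutyryloxy)-8-(methoxymethoxy)germacr-11(13)-en-12,9-olide | C=C1C(=O)O[C@@H]2[C@@H](OCOC)[C@H]1[C@@H](O)[C@H](OC(=O)C(C)C)[C@](C)(O)CCC[C@@H]2C | intermediate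
23 | (4R,5S,6R,7S,8S,9S,10S)-4,9-dihydroxy-5-(isobutyryloxy)-8-(methoxymethoxy)germacr-11(13)-en-12,6-olide | C=C1C(=O)O[C@@H]2[C@@H]1[C@H](OCOC)[C@@H](O)[C@@H](C)CCC[C@@](C)(O)[C@H]2OC(=O)C(C)C | intermediate
24 | (4R,5S,6R,7R,8S,10S)-4-hydroxy-5-(isobutyryloxy)-8-(methoxymethoxy)-9-oxogermacr-11(13)-en-12,6-olide | C=C1C(=O)O[C@@H]2[C@@H]1[C@H](OCOC)C(=O)[C@@H](C)CCC[C@@](C)(O)[C@H]2OC(=O)C(C)C | intermediate
25 | O8-bromomethyl ether of 26, formed in the flask | C=C1C(=O)O[C@@H]2[C@@H]1[C@H](OCBr)C(=O)[C@@H](C)CCC[C@@](C)(O)[C@H]2OC(=O)C(C)C | intermediate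
26 | (4R,5S,6R,7S,8S,10S)-4,8-dihydroxy-5-(isobutyryloxy)-9-oxogermacr-11(13)-en-12,6-olide (CNP0270933.1) | C=C1C(=O)O[C@@H]2[C@@H]1[C@H](O)C(=O)[C@@H](C)CCC[C@@](C)(O)[C@H]2OC(=O)C(C)C | target

**Step count**

Total steps: 17. Longest linear sequence: 16 (steps 1–7 and 9–17, from geraniol).

**Steps most likely to fail**

Step 14. The allylchromium may be consumed by intermolecular allylation (oligomers) or by protonation before the ten-membered ring closes, or the ring may close through the chair with C5 axial and give the C6 epimer. The fallback closes the same bond without a reducing metal. It sets out from 17: Pd2(dba)3 (cat.) and B2pin2 in DMSO at 50 °C (Miyaura borylation of the allylic bromide at the primary carbon) should give the pinacol allylboronate silyl ether F1. CSA (cat.) in MeOH at 0 °C should free the primary alcohol to the allylboronate alcohol F2, and Dess–Martin periodinane should give the allylboronate aldehyde F3. On warming in toluene (Sc(OTf)3 cat. if needed) F3 should close by intramolecular allylboration through the same ring-locked chair, and cleavage of the borate with triethanolamine comes back to the route at 22.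

Step 11. The allylic bromide may alkylate or deactivate the ruthenium carbene, or the carbene may fail to engage the 1,1-disubstituted acrylate so that only dimers form. The fallback sets out from 13 and brings in the bromomethyl group after the ring is made. Acryloyl chloride and i-Pr2NEt should give the plain C9 acrylate F4, which the same ruthenium catalyst should close to the unsubstituted pentenolide F5 (the best-precedented case of this metathesis). I2 and pyridine should give the α-iodo pentenolide F6; Stille coupling with Bu3SnCH2OH and Pd(PPh3)4 should give the α-hydroxymethyl pentenolide F7; an Appel reaction (CBr4, PPh3) comes back to the route at 17.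

Step 6. Hydrogen may be delivered with poor facial selectivity to this purely alkyl-substituted trisubstituted alkene. The fallback uses carboxylate-directed hydrogenation and sets out from 6: MnO2 should give the (E)-enal F8 and a Pinnick oxidation (NaClO2, NaH2PO4, 2-methyl-2-butene) the (E)-2-methyl-2-enoic acid F9. Hydrogenation with Ru(OAc)2[(S)-BINAP] in MeOH (ligand hand chosen for the S centre) should give the (S)-2-methyl acid F10, and BH3·SMe2 should reduce the acid in the presence of the isobutyrate and come back to the route at 7.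

**Further compounds**

F1 | step 14 | pinacol allylboronate silyl ether (Bpin in place of Br in 17) | CC1(C)OB(CC2=C[C@H](OCOC)[C@H]([C@@H](C)CCC[C@@](C)(O)[C@@H](OC(=O)C(C)C)CO[Si](C)(C)C(C)(C)C)OC2=O)OC1(C)C
F2 | step 14 | allylboronate alcohol (C6 primary OH) | CC1(C)OB(CC2=C[C@H](OCOC)[C@H]([C@@H](C)CCC[C@@](C)(O)[C@@H](OC(=O)C(C)C)CO)OC2=O)OC1(C)C
F3 | step 14 | allylboronate aldehyde (C6 = CHO) | CC1(C)OB(CC2=C[C@H](OCOC)[C@H]([C@@H](C)CCC[C@@](C)(O)[C@@H](OC(=O)C(C)C)C=O)OC2=O)OC1(C)C
F4 | step 11 | C9 acrylate of 13 | C=C[C@H](OCOC)[C@@H](OC(=O)C=C)[C@@H](C)CCC[C@@](C)(O)[C@@H](OC(=O)C(C)C)CO[Si](C)(C)C(C)(C)C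
F5 | step 11 | unsubstituted pentenolide (H in place of CH2Br in 17) | O=C1C=C[C@H](OCOC)[C@H]([C@@H](C)CCC[C@@](C)(O)[C@@H](OC(=O)C(C)C)CO[Si](C)(C)C(C)(C)C)O1
F6 | step 11 | α-iodo pentenolide | O=C1C(I)=C[C@H](OCOC)[C@H]([C@@H](C)CCC[C@@](C)(O)[C@@H](OC(=O)C(C)C)CO[Si](C)(C)C(C)(C)C)O1
F7 | step 11 | α-hydroxymethyl pentenolide | O=C1C(CO)=C[C@H](OCOC)[C@H]([C@@H](C)CCC[C@@](C)(O)[C@@H](OC(=O)C(C)C)CO[Si](C)(C)C(C)(C)C)O1
F8 | step 6 | (E)-enal from 6 | O=C/C(C)=C/CC[C@@](C)(O)[C@@H](OC(=O)C(C)C)CO[Si](C)(C)C(C)(C)C
F9 | step 6 | (E)-2-methyl-2-enoic acid from 6 | OC(=O)/C(C)=C/CC[C@@](C)(O)[C@@H](OC(=O)C(C)C)CO[Si](C)(C)C(C)(C)C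
F10 | step 6 | (S)-2-methyl carboxylic acid corresponding to 7 | OC(=O)[C@@H](C)CCC[C@@](C)(O)[C@@H](OC(=O)C(C)C)CO[Si](C)(C)C(C)(C)C
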